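4 questions stood on this flask, and I treated them as one question about two amounts.

| setting | Thursday's | Sunday's | Friday's | flask |
|---|---|---|---|---|
| starting material | 1 mM | 1.5 mM | 2 mM | 2.0 mM |
| partner | 8 mM | 8 mM | 8 mM | 8.00 mM |
| second reagent | 2.2 mM | 2.2 mM | 4.4 mM | 2.20 mM |
| third reagent | 8 mM (fed, over 40 s) | 8 mM (fed, over 40 s) | 8 mM (fed, over 40 s) | 8.00 mM (fed, over 40 s) |
| remark | run made earlier; the fed solution adds 1.0 times the starting volume | run made earlier; the fed solution adds 1.0 times the starting volume | run made earlier; the fed solution adds 1.0 times the starting volume | the fed solution adds 1.0 times the starting volume |
| time |  |  |  | 2.5 h |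

| run | time / h | target / % | side product / % |
|---|---|---|---|
| Thursday's | 0.417 | 96.7 | 3.1 |
| Thursday's | 1.00 | 96.7 | 3.9 |
| Thursday's | 2.00 | 96.9 | 3.4 |
| Thursday's | 3.00 | 96.6 | 3.3 |
| Sunday's | 0.417 | 97.0 | 2.8 |
| Sunday's | 1.00 | 96.8 | 2.9 |
| Sunday's | 2.00 | 97.3 | 3.5 |
| Sunday's | 3.00 | 97.2 | 3.3 |
| Friday's | 0.250 | 92.7 | 6.7 |
| Friday's | 0.500 | 92.7 | 6.6 |
| Friday's | 1.33 | 93.1 | 6.8 |
| Friday's | 3.00 | 93.3 | 6.9 |

(scatter of a reading: 0.3 percentage points)

- which holds at 2.5 h: what has brought the reaction to rest, or that it has not come to rest (forward and back rates have come level / the partner has run out first / all of the starting material has reacted / the third reagent has run out first / it is still moving / the second reagent has run out first)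
- how much target there is at 2.5 h, in percent of the starting material charged
- how much side product there is at 2.5 h, in percent of the starting material charged
- amount of target if the flask were left three thousand times as long, in percent of the starting material charged

- charges are per starting volume, the dose included; the dosed solution carries all of it
- on the list of suspects stand: starting material + partner -> intermediate A; starting material + second reagent -> side product; second reagent + intermediate A -> intermediate B; third reagent + intermediate B -> target
- the reaction counts as stopped when no species that holds the starting material changes by six tenths of a point or more over the second half of the time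

On the list of suspects, starting material meets partner to give intermediate A, or meets second reagent to give side product. Intermediate A then takes up second reagent to give intermediate B, which third reagent turns into target. So I counted one second reagent per starting material by either route, and I set c(second reagent), 2.20 mM, against c(starting material), 2.0 mM. I carried their ratio, the equivalents of second reagent per starting material, 1.10. The earlier runs stood at 2.20, 1.47 and 2.20, so this flask had the tightest ratio. Sunday's first reading, at 0.417 h, already summed to 99.8% in target and side product. Because the ratio in this flask stood above one, I took starting material as its limiting reagent, with 9.09% of the second reagent's charge left over.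

The forecast said: all of the starting material has reacted, target 97.5% (96.6% to 98.2%), side product 2.5% (1.8% to 3.3%), and target 97.5% (96.7% to 98.2%) if left far longer. One of its grounds was that “Every starting material uses one second reagent by either route”.

The flask gave: all of the starting material has reacted, target 97.2%, side product 2.82%, and target 97.2% when left far longer.

    starting material + partner → intermediate A (k = 1.78 L mol⁻¹ s⁻¹)
    starting material + second reagent → side product (k = 0.258 L mol⁻¹ s⁻¹)
    second reagent + intermediate A → intermediate B (k = 26.1 L mol⁻¹ s⁻¹)
    third reagent + intermediate B → target (k = 12.3 L mol⁻¹ s⁻¹)

At 0.0241 h the flask used starting material on the partner route and the side route at a ratio of 32. At 2.50 h it kept 9.09% of its second reagent, against the 9.09% that 1.10 equivalents leave. A neighbouring flask charged with 1.3 mM of second reagent stood at 0.650 equivalents, which by that count leaves 35.0% of the starting material charged without second reagent. In that neighbour, at 2.50 h, second reagent stood at 0%, target at 63.6% and intermediate A at 35.0%.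

The numbers in the tables are simulated for substances that don't exist; the scatter is artificial.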